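## Structural features

The target is a cyclohex-3-ene ring (C1–C6, C3=C4 alkene, methyl on C4, gem-dimethyl on C6) carrying two 5,7-dimethoxycoumarin units, each attached through its C8. Coumarin B is bonded directly to C2; coumarin A is joined to C1 through a single CH(OH) carbon. Three stereocentres stand in a row: the carbinol carbon (S), C1 (S) and C2 (R). The two ring substituents are trans, and C1 is wedged between the quaternary C6 and the aryl-bearing C2. The fragile groups are the two lactones (attacked by organometallics and hydroxide), the secondary benzylic alcohol on a doubly ortho-oxygenated arene (ionisation, and quinone methide formation once the neighbouring phenol is free), the allylic and benzylic C2–H, and the trisubstituted alkene. The real difficulty is steric and stereochemical: two di-ortho-substituted arenes crowd C1/C2, and the exocyclic carbinol configuration must be fixed relative to the ring without a C1-epimerisable ketone. The key step exploits the fact that the carbinol carbon is an isolated one-carbon unit between C1 of the cyclohexene and C8 of coumarin A, so it can be inserted between a C1 boronic ester and an aryl nucleophile, with the diol on boron setting its configuration. Each coumarin is treated as a 2-oxygenated 4,6-dimethoxyphenyl ring plus a three-carbon alkynoate, which keeps the lactones out of all organometallic chemistry.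

## Logic of the disconnections

26 ⇒ 25. Only the O–Si bond is cut. The benzylic hydroxyl must stay masked while the phenols are free, acylated and exposed to a Lewis-acidic gold catalyst. Nothing is gained in skeleton; the forward step must remove silicon without opening a lactone or ionising the carbinol.

25 ⇒ 24. Both C4–C4a bonds of the pyranones are cut. Lactones cannot coexist with the lithium reagents used earlier, so they are made last, from aryl alkynoates. Two heterocycles disappear and both arenes become simple trioxygenated benzenes. The forward step must close 6-endo-dig at the one free position ortho to each ester oxygen and spare the silyl ether.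

24 ⇒ 23 ⇒ 22 ⇒ 21. Two acyl C–O bonds, then two allyl–O bonds, then the Si–O bond are cut. This returns the product of the key step with both phenols as allyl ethers. The demand is a neutral deallylation and a carbinol that is never free next to a free phenol.

21 ⇒ 14 + 16 + 15. The C1–carbinol bond, the carbinol–aryl bond and the C–O bond are cut at once. The carbinol carbon becomes 16, ring A becomes 15 (as its lithium derivative 19), and the ring with C1, C2 and ring B becomes the boronic ester 14. This removes one stereocentre and two skeletal bonds and makes the route convergent. The forward step needs two consecutive 1,2-shifts at a congested boron, with the diol 11 choosing which chloride leaves.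

14 ⇒ 13 ⇒ 10 ⇒ 9. Only O-allyl, B–O and O–Si bonds are changed. The chiral diol is introduced through a trifluoroborate because a hindered pinacol ester does not exchange directly. The allyl group is put on ring B only after the copper–boryl step, where an allyl ether would itself be a substrate. The demand is that C1 and C2 are untouched.

9 ⇒ 8. The C1–B and C2–H bonds are cut. A syn addition of boron and hydrogen across C1=C2 of a 2-aryl diene sets both ring stereocentres and their trans relation in one catalytic step. The demand is boron at C1, protonation at C2 and not C4, and face selection by the ligand.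

8 ⇒ 2 + 5. The C2–aryl bond is cut, an sp2–sp2 bond made by cross-coupling. The aryl partner is used as an organozinc, because a 2,6-dioxygenated arylboronic acid would protodeboronate.

2 ⇒ 1, and 5 and 15 ⇒ 4 ⇒ 3. The C–O bond of the enol triflate, the O–Si and O–allyl bonds and the C–I bond are cut. One iodophenol 4 serves both arenes. The demands are α′-deprotonation of 1 and iodination of 3 between OH and OMe.

## Other disconnections considered

Alternative 1: The cut is through C2–C3 and C1–C6, so the carbocycle is assembled from a 2′-hydroxychalcone A2 and a silyloxydiene A3. In the forward step a chiral borate (from a triaryl borate and an axially chiral biaryl diol) chelates the hydroxyketone. The CH2 terminus of A3 adds to C2, and the enolate then closes C1 onto the dimethyl-bearing terminus, giving the trans ketone A1.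
- In its favour: ring, both arenes and the C1/C2 stereocentres arrive in one catalytic operation from two cheap fragments. The 2′-hydroxyl serves as ligating group and later as lactone oxygen. On step economy to the carbocycle it is clearly better than the chosen plan.
- Against it here: the second bond must form the quaternary C6 by attack on a β,β-disubstituted acceptor, so the sequence may stop after the first C–C bond. A1 carries C4 as a ketone, which must be enolised toward C3 and not C5 before triflation and methylation, with little bias. The carbinol carbon arrives as a very hindered aryl ketone, so the third stereocentre depends on a reduction of uncertain sense. The methoxymethyl ether needs acid next to an ionisable benzylic alcohol.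
- Comparison: the trans arrangement is the thermodynamically favoured one even with the ketone present, so on the C1/C2 relation it is the equal of the chosen plan. The decisive difference is mechanistic: the chosen plan fixes the carbinol by stereospecific 1,2-shifts and never makes C1 epimerisable. Overall step count would be similar or slightly lower, with risk concentrated on regiochemistry and the carbinol.

Alternative 2: The cut is through the two C4–C4a bonds. A cationic gold catalyst cyclises the bis(propiolate) A5 by double 6-endo-dig hydroarylation to the silyl ether A4.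
- In its favour: the lactones appear only after all basic and organometallic steps, both rings close at once, and the step is an isomerisation.
- Against it as the strategy-defining step: it addresses only the heterocycles and says nothing about the stereotriad or the hindered C–C bonds. It still needs a bis-phenol with a masked carbinol.
- Comparison: it is not a rival but a component. A5 and A4 are identical with 24 and 25, and the chosen plan uses this step as step 14, so the two are equal here.

Alternative 3: The cut is through two C–C bonds of the ring-B benzene, so the arene is built on C2. A siloxyalkyne A7 and 3-methoxycyclobutenone A8 are heated; the vinylketene from A8 undergoes [2+2] addition, electrocyclic opening and 6π closure to the phenol A6.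
- In its favour: no di-ortho-substituted arene has to be joined to a hindered carbon, regiochemistry is built into the cascade, no metal is needed, and the three ring oxygens emerge differentiated. On regiocontrol it is at least the equal of the iodination in the chosen plan.
- Against it here: the difficulty is only moved. A7 needs the trans C2-alkynyl cyclohexene with the carbinol side chain in place, and the ynol ether costs further steps. A6 must then be O-methylated and desilylated, and its methoxymethyl ether needs acid. The annulation requires heating a benzylic silyl ether on a very electron-rich ring.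
- Comparison: the chosen plan attaches ring B by coupling at an sp2 carbon, where hindrance matters little, so the structural benefit of building the arene is small. On step economy the alternative is longer by several steps.

Key step: step 10

Assumption: chloride selection in the dichloromethyl insertion follows the usual sense for boronic esters of C2-symmetric 1,2-diols ((R,R) gives the αS chloride, so the (S,S)-diol gives the αR chloride) and is not overturned by the ring stereocentres.

Remark on descriptors: the ring carbons are (1S,2S) in 9–14 and (1S,2R) in 18–26 with no spatial change, because boron ranks below carbon.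

Design changes made for safety:
- Ring B is carried as a silyl ether through the copper–boryl step and is allylated only afterwards.
- An arylzinc replaces the arylboronic acid in the coupling.
- The diol exchange runs through the trifluoroborate.
- Zinc salts are removed before the aryllithium is added in the key step.

## Steps

Step 1
Reactants: 1 isophorone (3,5,5-trimethylcyclohex-2-en-1-one)
Product: 2 3,3,5-trimethylcyclohexa-1,5-dien-1-yl trifluoromethanesulfonate
Conditions: LiN(i-Pr)2, THF, −78 °C; PhNTf2, −78 → 0 °C
Reagents that add atoms: N-phenylbis(trifluoromethanesulfonimide), O=S(=O)(N(c1ccccc1)S(=O)(=O)C(F)(F)F)C(F)(F)F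
Why: Kinetic deprotonation of the enone at the α′-methylene by the hindered amide gives the cross-conjugated lithium dienolate, which is trapped on oxygen (enol triflate formation).

Step 2
Reactants: 3 3,5-dimethoxyphenol
Product: 4 2-iodo-3,5-dimethoxyphenol
Conditions: NIS, CH2Cl2, −40 → 0 °C, dark
Reagents that add atoms: N-iodosuccinimide, O=C1CCC(=O)N1I
Why: Electrophilic aromatic iodination of a phenol; the two equivalent sites between OH and OMe are favoured statistically and by the smaller, hydrogen-bonding hydroxyl over the site between two methoxy groups, and the 4-iodo isomer is removed by chromatography.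

Step 3
Reactants: 4 2-iodo-3,5-dimethoxyphenol
Product: 5 tert-butyl(2-iodo-3,5-dimethoxyphenoxy)dimethylsilane
Conditions: TBSCl, imidazole, DMF, rt
Reagents that add atoms: tert-butyldimethylsilyl chloride, CC(C)(C)[Si](C)(C)Cl
Why: Standard phenol silylation; the silyl ether has no alkene and is inert to a copper–boryl species, which could add to an allyl ether and expel phenoxide.

Step 4
Reactants: 5 tert-butyl(2-iodo-3,5-dimethoxyphenoxy)dimethylsilane; 2 3,3,5-trimethylcyclohexa-1,5-dien-1-yl trifluoromethanesulfonate
Product: 8 tert-butyl[3,5-dimethoxy-2-(3,3,5-trimethylcyclohexa-1,5-dien-1-yl)phenoxy]dimethylsilane, via arylmagnesium chloride 6 (not isolated), via arylzinc chloride 7 (not isolated)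
Conditions: i-PrMgCl·LiCl, THF, 0 °C → rt; ZnCl2, 0 °C; 2, Pd(OAc)2 (3 mol %), SPhos (6 mol %), THF, 50 °C
Reagents that add atoms: none
Why: Iodine–magnesium exchange (assisted by the flanking oxygens and free of the oxygen-to-carbon silyl shift an aryllithium could undergo), transmetalation to zinc and Negishi coupling with the alkenyl triflate; the biarylphosphine copes with the di-ortho-substituted nucleophile.

Step 5
Reactants: 8 tert-butyl[3,5-dimethoxy-2-(3,3,5-trimethylcyclohexa-1,5-dien-1-yl)phenoxy]dimethylsilane
Product: 9 pinacol ester of (1S,2S)-trans-2-[2-(tert-butyldimethylsilyloxy)-4,6-dimethoxyphenyl]-4,6,6-trimethylcyclohex-3-en-1-ylboronic acid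
Conditions: CuCl (5 mol %), QuinoxP* (6 mol %), NaOt-Bu (10 mol %), B2pin2, MeOH (2 equiv), THF, 0 °C → rt
Reagents that add atoms: bis(pinacolato)diboron, CC1(C)OB(OC1(C)C)B1OC(C)(C)C(C)(C)O1
Why: Copper-catalysed enantioselective protoboration of a cyclic 1,3-diene: the ligated Cu–Bpin adds syn across C1=C2 with boron at the diene terminus C1 and copper at the allylic, benzylic C2, and methanol protonates C2 on the copper-bearing face, so B and H are cis and B and aryl trans; the ligand antipode is chosen to deliver (1S,2S).

Step 6
Reactants: 9 pinacol ester of (1S,2S)-trans-2-[2-(tert-butyldimethylsilyloxy)-4,6-dimethoxyphenyl]-4,6,6-trimethylcyclohex-3-en-1-ylboronic acid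
Product: 10 potassium (1S,2S)-trans-trifluoro[2-(2-hydroxy-4,6-dimethoxyphenyl)-4,6,6-trimethylcyclohex-3-en-1-yl]borate
Conditions: KHF2 (aq., excess), MeOH, rt; evaporation, acetone extraction, recrystallisation
Reagents that add atoms: potassium hydrogen difluoride, F.[F-].[K+]
Why: KHF2 converts the pinacol ester into the crystalline trifluoroborate and in the same operation cleaves the phenolic silyl ether (fluoride desilylation of aryl silyl ethers); recrystallisation of the salt can raise enantiomeric purity.

Step 7
Reactants: 10 potassium (1S,2S)-trans-trifluoro[2-(2-hydroxy-4,6-dimethoxyphenyl)-4,6,6-trimethylcyclohex-3-en-1-yl]borate; 11 (1S,2S)-1,2-dicyclohexylethane-1,2-diol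
Product: 13 (4S,5S)-4,5-dicyclohexyl-2-[(1S,2S)-2-(2-hydroxy-4,6-dimethoxyphenyl)-4,6,6-trimethylcyclohex-3-en-1-yl]-1,3,2-dioxaborolane, via boronic acid 12 (not isolated)
Conditions: TMSCl, H2O, MeCN, 0 °C → rt; 11, MgSO4, Et2O, rt; aq. NaHCO3 wash
Reagents that add atoms: none
Why: Fluorophile-assisted hydrolysis of the trifluoroborate to the boronic acid, then condensation with the C2-symmetric diol; this two-stage exchange is used because direct transesterification of a hindered pinacol ester is unfavourable, and the diastereomeric ester allows a further purity upgrade.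

Step 8
Reactants: 13 (4S,5S)-4,5-dicyclohexyl-2-[(1S,2S)-2-(2-hydroxy-4,6-dimethoxyphenyl)-4,6,6-trimethylcyclohex-3-en-1-yl]-1,3,2-dioxaborolane
Product: 14 (4S,5S)-2-{(1S,2S)-2-[2-(allyloxy)-4,6-dimethoxyphenyl]-4,6,6-trimethylcyclohex-3-en-1-yl}-4,5-dicyclohexyl-1,3,2-dioxaborolane
Conditions: allyl bromide, K2CO3, DMF, rt
Reagents that add atoms: allyl bromide, C=CCBr
Why: Williamson O-allylation of the phenol; the dioxaborolane is inert to carbonate, and the allyl group, introduced only after the copper step, lets both phenols be released together later under neutral palladium catalysis.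

Step 9
Reactants: 4 2-iodo-3,5-dimethoxyphenol
Product: 15 1-(allyloxy)-2-iodo-3,5-dimethoxybenzene
Conditions: allyl bromide, K2CO3, acetone, reflux
Reagents that add atoms: allyl bromide, C=CCBr
Why: Williamson etherification; the iodide fixes where lithium will sit, which direct lithiation of an allyl ether would not.

Step 10
Reactants: 14 (4S,5S)-2-{(1S,2S)-2-[2-(allyloxy)-4,6-dimethoxyphenyl]-4,6,6-trimethylcyclohex-3-en-1-yl}-4,5-dicyclohexyl-1,3,2-dioxaborolane; 16 dichloromethane; 15 1-(allyloxy)-2-iodo-3,5-dimethoxybenzene
Product: 21 (S)-[2-(allyloxy)-4,6-dimethoxyphenyl]{(1S,2R)-2-[2-(allyloxy)-4,6-dimethoxyphenyl]-4,6,6-trimethylcyclohex-3-en-1-yl}methanol, via dichloromethyllithium 17 (not isolated), via α-chloro boronic ester 18 (not isolated), via aryllithium 19 (not isolated), via benzylic boronic ester 20 (not isolated)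
Conditions: 16, n-BuLi, THF, −100 °C; 14; ZnCl2, −100 °C → rt; solvent swap to pentane, filtration under argon; 19 (from 15, n-BuLi, THF, −78 °C), THF, −78 → 0 °C; NaOH, H2O2, THF/H2O, 0 °C → rt
Reagents that add atoms: hydrogen peroxide, OO
Why: Dichloromethyllithium adds to boron of 14, and ZnCl2 promotes migration of C1 from boron to carbon with retention at C1 while one chloride leaves; the (S,S)-diol differentiates the two diastereotopic chlorides and should give the αR chloride 18. The zinc salts are then removed, since they would consume the aryllithium by transmetalation. Aryllithium 19 adds to boron of 18 and the aryl group migrates with inversion at the α-carbon, displacing the second chloride to give 20. Alkaline peroxide replaces boron by hydroxyl with retention, so the S carbinol follows from reagent control. The closest known reaction type is the Matteson homologation of chiral diol boronic esters with stereospecific displacement of the α-chloride by an organometallic and oxidative work-up. No ring is closed. The one new stereocentre, the carbinol carbon, is controlled by the diol on boron together with the inversion–retention sequence; C1 and C2 are untouched because C1 migrates with retention and never has a carbonyl neighbour. The step needs borate formation at a boron next to the quaternary C6, which the small carbenoid permits, and it needs the aryl shift to outrun β-elimination from 18, which low temperature and the high migratory aptitude of the electron-rich aryl group favour.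

Step 11
Reactants: 21 (S)-[2-(allyloxy)-4,6-dimethoxyphenyl]{(1S,2R)-2-[2-(allyloxy)-4,6-dimethoxyphenyl]-4,6,6-trimethylcyclohex-3-en-1-yl}methanol
Product: 22 triethylsilyl ether of 21
Conditions: TESOTf, 2,6-lutidine, CH2Cl2, −78 → −20 °C
Reagents that add atoms: triethylsilyl trifluoromethanesulfonate, CC[Si](CC)(CC)OS(=O)(=O)C(F)(F)F
Why: Silylation of a hindered secondary alcohol with a silyl triflate and a hindered base; the cold, buffered medium avoids ionisation of the electron-rich benzylic position.

Step 12
Reactants: 22 triethylsilyl ether of 21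
Product: 23 2-[(S)-{(1S,2R)-2-(2-hydroxy-4,6-dimethoxyphenyl)-4,6,6-trimethylcyclohex-3-en-1-yl}(triethylsilyloxy)methyl]-3,5-dimethoxyphenol
Conditions: Pd(PPh3)4 (5 mol %), morpholine, THF, rt
Reagents that add atoms: none
Why: Tsuji–Trost deallylation: zerovalent palladium ionises both aryl allyl ethers and morpholine traps the allyl fragments; the medium is neutral and non-protic, so the silyl ether neither migrates to the new phenoxide nor is lost.

Step 13
Reactants: 23 2-[(S)-{(1S,2R)-2-(2-hydroxy-4,6-dimethoxyphenyl)-4,6,6-trimethylcyclohex-3-en-1-yl}(triethylsilyloxy)methyl]-3,5-dimethoxyphenol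
Product: 24 bis(propiolate) ester of 23 (both phenols as prop-2-ynoates)
Conditions: propiolic acid, DCC, DMAP (5 mol %), CH2Cl2, −20 → 0 °C
Reagents that add atoms: propiolic acid, C#CC(=O)O
Why: Carbodiimide (Steglich-type) esterification of phenols; low temperature and little DMAP suppress conjugate addition of phenol to the alkynoate.

Step 14
Reactants: 24 bis(propiolate) ester of 23
Product: 25 triethylsilyl ether of the target (both 5,7-dimethoxycoumarin rings formed)
Conditions: AuCl(PPh3) (10 mol %), AgOTf (10 mol %), CH2Cl2, rt
Reagents that add atoms: none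
Why: Gold-catalysed intramolecular hydroarylation of aryl alkynoates: each activated alkyne is attacked 6-endo-dig by the only free carbon ortho to its ester oxygen (also ortho and para to methoxy groups), forming both C4–C4a bonds and both pyranones.

Step 15
Reactants: 25 triethylsilyl ether of the target
Product: 26 8-[(S)-hydroxy{(1S,2R)-2-(5,7-dimethoxy-2-oxo-2H-chromen-8-yl)-4,6,6-trimethylcyclohex-3-en-1-yl}methyl]-5,7-dimethoxy-2H-chromen-2-one (target)
Conditions: HF·pyridine, pyridine, THF, 0 °C → rt
Reagents that add atoms: none
Why: Buffered fluoride desilylation; the medium is neither basic enough to open the lactones nor acidic enough to ionise the carbinol, which is now on a less electron-rich coumarin ring.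

## Compound list

1 | isophorone (3,5,5-trimethylcyclohex-2-en-1-one) | CC1=CC(=O)CC(C)(C)C1 | starting material
2 | 3,3,5-trimethylcyclohexa-1,5-dien-1-yl trifluoromethanesulfonate | CC1=CC(OS(=O)(=O)C(F)(F)F)=CC(C)(C)C1 | intermediate
3 | 3,5-dimethoxyphenol | COc1cc(O)cc(OC)c1 | starting material
4 | 2-iodo-3,5-dimethoxyphenol | COc1cc(O)c(I)c(OC)c1 | intermediate
5 | tert-butyl(2-iodo-3,5-dimethoxyphenoxy)dimethylsilane | COc1cc(O[Si](C)(C)C(C)(C)C)c(I)c(OC)c1 | intermediate
6 | [2-(tert-butyldimethylsilyloxy)-4,6-dimethoxyphenyl]magnesium chloride | COc1cc(O[Si](C)(C)C(C)(C)C)c([Mg]Cl)c(OC)c1 | intermediate (not isolated)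
7 | [2-(tert-butyldimethylsilyloxy)-4,6-dimethoxyphenyl]zinc chloride | COc1cc(O[Si](C)(C)C(C)(C)C)c([Zn]Cl)c(OC)c1 | intermediate (not isolated)
8 | tert-butyl[3,5-dimethoxy-2-(3,3,5-trimethylcyclohexa-1,5-dien-1-yl)phenoxy]dimethylsilane | CC1=CC(c2c(OC)cc(OC)cc2O[Si](C)(C)C(C)(C)C)=CC(C)(C)C1 | intermediate
9 | pinacol ester of (1S,2S)-trans-2-[2-(tert-butyldimethylsilyloxy)-4,6-dimethoxyphenyl]-4,6,6-trimethylcyclohex-3-en-1-ylboronic acid | B1(OC(C)(C)C(C)(C)O1)[C@H]1[C@H](c2c(OC)cc(OC)cc2O[Si](C)(C)C(C)(C)C)C=C(C)CC1(C)C | intermediate
10 | potassium (1S,2S)-trans-trifluoro[2-(2-hydroxy-4,6-dimethoxyphenyl)-4,6,6-trimethylcyclohex-3-en-1-yl]borate | [K+].F[B-](F)(F)[C@H]1[C@H](c2c(OC)cc(OC)cc2O)C=C(C)CC1(C)C | intermediate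
11 | (1S,2S)-1,2-dicyclohexylethane-1,2-diol | O[C@@H](C1CCCCC1)[C@H](C1CCCCC1)O | starting material
12 | (1S,2S)-trans-2-(2-hydroxy-4,6-dimethoxyphenyl)-4,6,6-trimethylcyclohex-3-en-1-ylboronic acid | OB(O)[C@H]1[C@H](c2c(OC)cc(OC)cc2O)C=C(C)CC1(C)C | intermediate (not isolated)
13 | (4S,5S)-4,5-dicyclohexyl-2-[(1S,2S)-2-(2-hydroxy-4,6-dimethoxyphenyl)-4,6,6-trimethylcyclohex-3-en-1-yl]-1,3,2-dioxaborolane | B1(O[C@@H](C2CCCCC2)[C@H](C2CCCCC2)O1)[C@H]1[C@H](c2c(OC)cc(OC)cc2O)C=C(C)CC1(C)C | intermediate
14 | (4S,5S)-2-{(1S,2S)-2-[2-(allyloxy)-4,6-dimethoxyphenyl]-4,6,6-trimethylcyclohex-3-en-1-yl}-4,5-dicyclohexyl-1,3,2-dioxaborolane | B1(O[C@@H](C2CCCCC2)[C@H](C2CCCCC2)O1)[C@H]1[C@H](c2c(OC)cc(OC)cc2OCC=C)C=C(C)CC1(C)C | intermediate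
15 | 1-(allyloxy)-2-iodo-3,5-dimethoxybenzene | C=CCOc1cc(OC)cc(OC)c1I | intermediate
16 | dichloromethane | ClCCl | starting material
17 | dichloromethyllithium | [Li]C(Cl)Cl | intermediate (not isolated)
18 | (4S,5S)-2-[(R)-chloro{(1S,2R)-2-[2-(allyloxy)-4,6-dimethoxyphenyl]-4,6,6-trimethylcyclohex-3-en-1-yl}methyl]-4,5-dicyclohexyl-1,3,2-dioxaborolane | Cl[C@H](B1O[C@@H](C2CCCCC2)[C@H](C2CCCCC2)O1)[C@H]1[C@H](c2c(OC)cc(OC)cc2OCC=C)C=C(C)CC1(C)C | intermediate (not isolated)
19 | [2-(allyloxy)-4,6-dimethoxyphenyl]lithium | C=CCOc1cc(OC)cc(OC)c1[Li] | intermediate (not isolated)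
20 | (4S,5S)-2-[(S)-[2-(allyloxy)-4,6-dimethoxyphenyl]{(1S,2R)-2-[2-(allyloxy)-4,6-dimethoxyphenyl]-4,6,6-trimethylcyclohex-3-en-1-yl}methyl]-4,5-dicyclohexyl-1,3,2-dioxaborolane | C=CCOc1cc(OC)cc(OC)c1[C@@H](B1O[C@@H](C2CCCCC2)[C@H](C2CCCCC2)O1)[C@H]1[C@H](c2c(OC)cc(OC)cc2OCC=C)C=C(C)CC1(C)C | intermediate (not isolated)
21 | (S)-[2-(allyloxy)-4,6-dimethoxyphenyl]{(1S,2R)-2-[2-(allyloxy)-4,6-dimethoxyphenyl]-4,6,6-trimethylcyclohex-3-en-1-yl}methanol | C=CCOc1cc(OC)cc(OC)c1[C@@H](O)[C@H]1[C@H](c2c(OC)cc(OC)cc2OCC=C)C=C(C)CC1(C)C | intermediate
22 | triethylsilyl ether of 21 | C=CCOc1cc(OC)cc(OC)c1[C@@H](O[Si](CC)(CC)CC)[C@H]1[C@H](c2c(OC)cc(OC)cc2OCC=C)C=C(C)CC1(C)C | intermediate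
23 | 2-[(S)-{(1S,2R)-2-(2-hydroxy-4,6-dimethoxyphenyl)-4,6,6-trimethylcyclohex-3-en-1-yl}(triethylsilyloxy)methyl]-3,5-dimethoxyphenol | Oc1cc(OC)cc(OC)c1[C@@H](O[Si](CC)(CC)CC)[C@H]1[C@H](c2c(OC)cc(OC)cc2O)C=C(C)CC1(C)C | intermediate
24 | bis(prop-2-ynoate) ester of 23 | C#CC(=O)Oc1cc(OC)cc(OC)c1[C@@H](O[Si](CC)(CC)CC)[C@H]1[C@H](c2c(OC)cc(OC)cc2OC(=O)C#C)C=C(C)CC1(C)C | intermediate
25 | triethylsilyl ether of the target | COc1cc(OC)c2ccc(=O)oc2c1[C@@H](O[Si](CC)(CC)CC)[C@H]1[C@H](c2c(OC)cc(OC)c3ccc(=O)oc23)C=C(C)CC1(C)C | intermediate
26 | 8-[(S)-hydroxy{(1S,2R)-2-(5,7-dimethoxy-2-oxo-2H-chromen-8-yl)-4,6,6-trimethylcyclohex-3-en-1-yl}methyl]-5,7-dimethoxy-2H-chromen-2-one | COc1cc(OC)c2ccc(=O)oc2c1[C@@H](O)[C@H]1[C@H](c2c(OC)cc(OC)c3ccc(=O)oc23)C=C(C)CC1(C)C | target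

## Step count and least certain steps

Total: 15 steps. Longest linear sequence: 13 steps (3 to 26 through steps 2–8 and 10–15).

Step 10 (key step). The most likely failure is that the second 1,2-shift is outpaced. Borate formation between the di-ortho-substituted aryllithium and the congested α-chloro boronic ester may be slow, so that β-elimination of chloride or chloride exchange at the α-carbon takes over. A mismatch between ring stereocentres and diol in the first shift is the second concern. The fallback sets out from 14 and returns at 21, replacing the stereospecific shift by carbonyl addition. Insertion of chloromethyllithium (ICH2Cl, n-BuLi, THF, −78 °C) gives the homologated boronic ester F1. Oxidation (NaBO3, THF/H2O) gives the primary alcohol F2, and Dess–Martin periodinane gives the aldehyde F3, whose trans arrangement is the stable one. Addition of aryllithium 19 gives 21 together with its carbinol epimer. If the addition is unselective, the mixture is oxidised to the aryl ketone F4 and reduced under reagent control (oxazaborolidine-catalysed borane reduction) to 21.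

Step 5. The most likely failure is poor facial discrimination by the ligand on a diene whose aryl group is twisted out of conjugation, giving low enantiomeric purity; protonation at C4 instead of C2 and slow borylcupration next to the quaternary C6 are lesser concerns. The fallback sets out from 8 and returns at 13, replacing catalyst control by resolution through the diol already required. Protoboration with an achiral catalyst (CuCl, Xantphos, NaOt-Bu, B2pin2, MeOH) gives 9 together with its enantiomer, the (1R,2R) pinacol ester F5. Steps 6 and 7 on the mixture give 10 with the enantiomeric trifluoroborate F6, and then 13 with the diastereomeric (1R,2R) diol ester F7. F7 is removed by crystallisation or chromatography.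

Step 14. The most likely failure is ionisation or elimination at the benzylic silyl ether under the Lewis-acidic gold and silver salts, or slow closure of the ring-A ester held in an unfavourable conformation by the neighbouring carbinol substituent. The fallback sets out from 23 and returns at 25, building the pyranones by carbonyl olefination. Ortho-formylation of both phenols (MgCl2, Et3N, paraformaldehyde, MeCN, reflux) gives the bis-salicylaldehyde F8. Treatment with (triphenylphosphoranylidene)ketene in toluene at 80 °C acylates each phenol and closes each lactone by intramolecular Wittig reaction, giving 25.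

Step 2. The most likely failure is incomplete regiocontrol, with iodination between the two methoxy groups competing and the isomers hard to separate. The fallback sets out from 3 and returns at 4, replacing electrophilic substitution by directed metalation. Protection (MOMCl, i-Pr2NEt) gives the methoxymethyl ether F9. Lithiation between the acetal oxygen and a methoxy group (n-BuLi, THF, 0 °C) and quenching with I2 gives the iodide F10, and HCl in MeOH gives 4.

Step 4. The most likely failure is slow transmetalation or reductive elimination with the di-ortho-substituted arylzinc, leading to reduction of the iodide and homocoupling. The fallback sets out from 2 and returns at 8, with the polarity reversed. Borylation of the triflate (B2pin2, PdCl2(PPh3)2, PPh3, KOPh, toluene, 50 °C) gives the dienyl pinacol boronate F11. Suzuki coupling of F11 with the aryl iodide 5 (Pd(OAc)2, SPhos, K3PO4, dioxane/H2O, 80 °C) gives 8; no 2,6-dioxygenated arylboron species is involved.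

## Further compounds

F1 | step 10 | (4S,5S)-2-({(1S,2R)-2-[2-(allyloxy)-4,6-dimethoxyphenyl]-4,6,6-trimethylcyclohex-3-en-1-yl}methyl)-4,5-dicyclohexyl-1,3,2-dioxaborolane | B1(O[C@@H](C2CCCCC2)[C@H](C2CCCCC2)O1)C[C@H]1[C@H](c2c(OC)cc(OC)cc2OCC=C)C=C(C)CC1(C)C
F2 | step 10 | {(1S,2R)-2-[2-(allyloxy)-4,6-dimethoxyphenyl]-4,6,6-trimethylcyclohex-3-en-1-yl}methanol | OC[C@H]1[C@H](c2c(OC)cc(OC)cc2OCC=C)C=C(C)CC1(C)C
F3 | step 10 | (1S,2R)-2-[2-(allyloxy)-4,6-dimethoxyphenyl]-4,6,6-trimethylcyclohex-3-ene-1-carbaldehyde | O=C[C@H]1[C@H](c2c(OC)cc(OC)cc2OCC=C)C=C(C)CC1(C)C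
F4 | step 10 | [2-(allyloxy)-4,6-dimethoxyphenyl]{(1S,2R)-2-[2-(allyloxy)-4,6-dimethoxyphenyl]-4,6,6-trimethylcyclohex-3-en-1-yl}methanone | C=CCOc1cc(OC)cc(OC)c1C(=O)[C@H]1[C@H](c2c(OC)cc(OC)cc2OCC=C)C=C(C)CC1(C)C
F5 | step 5 | pinacol ester of (1R,2R)-trans-2-[2-(tert-butyldimethylsilyloxy)-4,6-dimethoxyphenyl]-4,6,6-trimethylcyclohex-3-en-1-ylboronic acid (enantiomer of 9) | B1(OC(C)(C)C(C)(C)O1)[C@@H]1[C@@H](c2c(OC)cc(OC)cc2O[Si](C)(C)C(C)(C)C)C=C(C)CC1(C)C
F6 | step 5 | potassium (1R,2R)-trans-trifluoro[2-(2-hydroxy-4,6-dimethoxyphenyl)-4,6,6-trimethylcyclohex-3-en-1-yl]borate (enantiomer of 10) | [K+].F[B-](F)(F)[C@@H]1[C@@H](c2c(OC)cc(OC)cc2O)C=C(C)CC1(C)C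
F7 | step 5 | (4S,5S)-4,5-dicyclohexyl-2-[(1R,2R)-2-(2-hydroxy-4,6-dimethoxyphenyl)-4,6,6-trimethylcyclohex-3-en-1-yl]-1,3,2-dioxaborolane (diastereomer of 13) | B1(O[C@@H](C2CCCCC2)[C@H](C2CCCCC2)O1)[C@@H]1[C@@H](c2c(OC)cc(OC)cc2O)C=C(C)CC1(C)C
F8 | step 14 | 3-[(S)-{(1S,2R)-2-(3-formyl-2-hydroxy-4,6-dimethoxyphenyl)-4,6,6-trimethylcyclohex-3-en-1-yl}(triethylsilyloxy)methyl]-2-hydroxy-4,6-dimethoxybenzaldehyde | COc1cc(OC)c(C=O)c(O)c1[C@@H](O[Si](CC)(CC)CC)[C@H]1[C@H](c2c(OC)cc(OC)c(C=O)c2O)C=C(C)CC1(C)C
F9 | step 2 | 1,3-dimethoxy-5-(methoxymethoxy)benzene | COCOc1cc(OC)cc(OC)c1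
F10 | step 2 | 2-iodo-1,5-dimethoxy-3-(methoxymethoxy)benzene | COCOc1cc(OC)cc(OC)c1I
F11 | step 4 | 4,4,5,5-tetramethyl-2-(3,3,5-trimethylcyclohexa-1,5-dien-1-yl)-1,3,2-dioxaborolane | CC1=CC(B2OC(C)(C)C(C)(C)O2)=CC(C)(C)C1
A1 | alternative 1 | (4S,5R)-trans-4-(2-hydroxy-4,6-dimethoxybenzoyl)-5-[2-(methoxymethoxy)-4,6-dimethoxyphenyl]-3,3-dimethylcyclohexanone (ring carbons as C1 and C2 of the target) | COc1cc(OC)c(C(=O)[C@H]2[C@H](c3c(OC)cc(OC)cc3OCOC)CC(=O)CC2(C)C)c(O)c1
A2 | alternative 1 | (E)-1-(2-hydroxy-4,6-dimethoxyphenyl)-3-[2-(methoxymethoxy)-4,6-dimethoxyphenyl]prop-2-en-1-one | COc1cc(OC)c(C(=O)/C=C/c2c(OC)cc(OC)cc2OCOC)c(O)c1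
A3 | alternative 1 | 4-methyl-2-(trimethylsilyloxy)penta-1,3-diene | C=C(O[Si](C)(C)C)C=C(C)C
A4 | alternative 2 | triethylsilyl ether of the target (identical with 25) | COc1cc(OC)c2ccc(=O)oc2c1[C@@H](O[Si](CC)(CC)CC)[C@H]1[C@H](c2c(OC)cc(OC)c3ccc(=O)oc23)C=C(C)CC1(C)C
A5 | alternative 2 | bis(prop-2-ynoate) of the silyl-protected bis-phenol (identical with 24) | C#CC(=O)Oc1cc(OC)cc(OC)c1[C@@H](O[Si](CC)(CC)CC)[C@H]1[C@H](c2c(OC)cc(OC)cc2OC(=O)C#C)C=C(C)CC1(C)C
A6 | alternative 3 | 2-{(1R,6S)-6-[(S)-[2-(methoxymethoxy)-4,6-dimethoxyphenyl](triethylsilyloxy)methyl]-3,5,5-trimethylcyclohex-2-en-1-yl}-5-methoxy-3-(triisopropylsilyloxy)phenol | COCOc1cc(OC)cc(OC)c1[C@@H](O[Si](CC)(CC)CC)[C@H]1[C@H](c2c(O)cc(OC)cc2O[Si](C(C)C)(C(C)C)C(C)C)C=C(C)CC1(C)C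
A7 | alternative 3 | triisopropylsilyl ynol ether at C2: cyclohex-3-ene with C2–C≡C–OSi(i-Pr)3 trans to the C1 side chain (S)-CH(OSiEt3)[2-(methoxymethoxy)-4,6-dimethoxyphenyl] | COCOc1cc(OC)cc(OC)c1[C@@H](O[Si](CC)(CC)CC)[C@H]1[C@H](C#CO[Si](C(C)C)(C(C)C)C(C)C)C=C(C)CC1(C)C
A8 | alternative 3 | 3-methoxycyclobut-2-en-1-one | COC1=CC(=O)C1
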